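**Retrosynthetic overview**
- Last bond: C10–C11 (sp3–sp2), made by hydroboration and B-alkyl Suzuki coupling of the west-plus-chain diene with the (Z)-enol triflate of the east lactone; retention at the triflate fixes the Z-alkylidene.
- The east γ-lactone ring comes ready-made from the chiral pool ((S)-5-(hydroxymethyl)butyrolactone); the isobutenyl group is added by Wittig reaction, C11 by α-formylation, and the Z-triflate by chelation-controlled triflation.
- The west butenolide ring is closed by Wittig olefination of a (4R)-4-alkyl-1,3-dioxan-5-one, then acid-induced acetonide loss and lactonisation; acetylation follows.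
- C1 stereocentre and C1–C2 bond: proposed enantioselective palladium-catalysed allylation of the dioxanone silyl enol ether with a geraniol-derived trienyl carbonate (the new step).
- The chain comes from geraniol (SeO2 oxidation, methylenation). Ring order: east lactone (present from the start), 1,3-dioxane (temporary), butenolide (last ring formed).

Locants used below: C1 = acetoxy carbon, C2–C10 = chain, C11 = exocyclic =CH, C12/C13/C14 = lactone α/β/γ carbons.
Target as read from the SMILES: C1 is R, C14 is S, C3=C4 and C7=C8 are E, C11=C12 is Z (chain cis to the lactone C=O).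
Assumption: in step 6 the (R,R)-ligand is taken to give the 4R ketone; if the first run shows the opposite sense, the (S,S)-ligand is used and nothing else changes.

**Route**

Step 1
Reactants: 1 geraniol
Product: 2 methyl (2E)-3,7-dimethylocta-2,6-dien-1-yl carbonate
Conditions: ClCO2Me, pyridine, CH2Cl2, 0 °C → rt
Reagents that add atoms: methyl chloroformate, COC(=O)Cl
Why: Acylation of the primary allylic alcohol by the chloroformate (carbonate formation) touches neither alkene; the carbonate is the later leaving group for π-allyl formation and deactivates the 2,3-alkene toward SeO2.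

Step 2
Reactants: 2 methyl (2E)-3,7-dimethylocta-2,6-dien-1-yl carbonate
Product: 3 methyl (2E,6E)-8-hydroxy-3,7-dimethylocta-2,6-dien-1-yl carbonate
Conditions: SeO2 (10 mol%), t-BuOOH (70% aq.), salicylic acid (10 mol%), CH2Cl2, rt
Reagents that add atoms: tert-butyl hydroperoxide, CC(C)(C)OO (oxygen relayed through catalytic selenium dioxide, O=[Se]=O)
Why: Sharpless SeO2 allylic oxidation (ene reaction then 2,3-sigmatropic shift) attacks the electron-rich terminal isopropylidene group and oxidises its E-methyl group, so the new C7=C8 alkene is E.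

Step 3
Reactants: 3 methyl (2E,6E)-8-hydroxy-3,7-dimethylocta-2,6-dien-1-yl carbonate
Product: 4 methyl (2E,6E)-3,7-dimethyl-8-oxoocta-2,6-dien-1-yl carbonate
Conditions: MnO2 (activated, excess), CH2Cl2, rt
Reagents that add atoms: none
Why: MnO2 oxidises allylic alcohols chemoselectively to enals without E/Z isomerisation.

Step 4
Reactants: 4 methyl (2E,6E)-3,7-dimethyl-8-oxoocta-2,6-dien-1-yl carbonate
Product: 5 methyl (2E,6E)-3,7-dimethylnona-2,6,8-trien-1-yl carbonate
Conditions: Ph3PCH3Br, n-BuLi, THF, 0 °C; then 4, −78 → 0 °C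
Reagents that add atoms: methyltriphenylphosphonium bromide, C[P+](c1ccccc1)(c1ccccc1)c1ccccc1.[Br-]
Why: Wittig methylenation of the enal at low temperature is much faster than attack on the carbonate and gives the 1,3-diene whose terminal vinyl group is the latent C10 nucleophile.

Step 5
Reactants: 6 2,2-dimethyl-1,3-dioxan-5-one
Product: 7 [(2,2-dimethyl-4H-1,3-dioxin-5-yl)oxy](trimethyl)silane
Conditions: Me3SiOTf, Et3N, CH2Cl2, 0 °C
Reagents that add atoms: trimethylsilyl trifluoromethanesulfonate, C[Si](C)(C)OS(=O)(=O)C(F)(F)F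
Why: Soft enolisation and O-silylation of the symmetrical ketone gives the silyl enol ether and avoids the self-aldol reaction of the free dioxanone enolate.

Step 6
Reactants: 5 methyl (2E,6E)-3,7-dimethylnona-2,6,8-trien-1-yl carbonate; 7 [(2,2-dimethyl-4H-1,3-dioxin-5-yl)oxy](trimethyl)silane (1.3 equiv)
Product: 8 (4R)-4-[(2E,6E)-3,7-dimethylnona-2,6,8-trien-1-yl]-2,2-dimethyl-1,3-dioxan-5-one
Conditions: Pd2(dba)3·CHCl3 (2.5 mol%), (R,R)-ANDEN-phenyl Trost ligand (6 mol%), Bu4N Ph3SiF2 (5 mol%), toluene, 0 °C → rt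
Reagents that add atoms: none
Why: Proposed new method: enantioselective palladium-catalysed allylation of the unsubstituted dihydroxyacetone-acetonide silyl enol ether with a 3,3-disubstituted (geranyl-type) allylic carbonate, creating a tertiary α-oxy stereocentre. The zerovalent palladium–ligand complex ionises the carbonate to a syn π-allyl cation and methyl carbonate, which loses CO2. The methoxide (fluoride for the first turnover) removes the silyl group of 7, so the enolate exists only as the counter-ion of the π-allyl cation and never accumulates. Outer-sphere attack occurs at the unsubstituted CH2 terminus because the other terminus is fully substituted, which gives the linear product. The E geometry is kept because syn/anti exchange would need a σ-bond to palladium at the tertiary carbon. The chiral pocket of the ligand selects the enolate face and sets C1 (taken as R, see assumption). The tertiary centre is not racemised because no free base remains once methoxide is trapped on silicon. Closest known reaction type: Tsuji–Trost asymmetric allylic alkylation of silyl enol ethers or enol carbonates, which as far as I know is established for α-substituted dioxanone enol ethers with the parent allyl group but not for the parent enolate with a 3,3-disubstituted allyl partner.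

Step 7
Reactants: 8 (4R)-4-[(2E,6E)-3,7-dimethylnona-2,6,8-trien-1-yl]-2,2-dimethyl-1,3-dioxan-5-one
Product: 9 ethyl (2E)-2-[(4R)-4-[(2E,6E)-3,7-dimethylnona-2,6,8-trien-1-yl]-2,2-dimethyl-1,3-dioxan-5-ylidene]acetate
Conditions: Ph3P=CHCO2Et (1.5 equiv), CH2Cl2, rt
Reagents that add atoms: ethyl (triphenylphosphoranylidene)acetate, CCOC(=O)C=P(c1ccccc1)(c1ccccc1)c1ccccc1
Why: Wittig olefination with the stabilised ylide works because the two α-oxygen atoms activate the ketone; allylic 1,3-strain places the ester on the side of the unsubstituted CH2O carbon (E), and the neutral ylide leaves the α-stereocentre untouched.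

Step 8
Reactants: 9 ethyl (2E)-2-[(4R)-4-[(2E,6E)-3,7-dimethylnona-2,6,8-trien-1-yl]-2,2-dimethyl-1,3-dioxan-5-ylidene]acetate
Product: 11 4-[(1R,3E,7E)-1-hydroxy-4,8-dimethyldeca-3,7,9-trien-1-yl]furan-2(5H)-one, via dihydroxy ester 10 (not isolated)
Conditions: p-TsOH·H2O (10 mol%), THF–H2O (4:1), 40 °C
Reagents that add atoms: none
Why: Acid-catalysed acetonide hydrolysis frees both hydroxyl groups, and only the primary one is cis to the ester across the E alkene, so lactonisation (intramolecular transesterification) gives the 4-substituted butenolide with C1 unchanged.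

Step 9
Reactants: 11 4-[(1R,3E,7E)-1-hydroxy-4,8-dimethyldeca-3,7,9-trien-1-yl]furan-2(5H)-one
Product: 12 (1R,3E,7E)-4,8-dimethyl-1-(5-oxo-2,5-dihydrofuran-3-yl)deca-3,7,9-trien-1-yl acetate
Conditions: Ac2O, pyridine, DMAP (cat.), CH2Cl2, 0 °C
Reagents that add atoms: acetic anhydride, CC(=O)OC(C)=O
Why: DMAP-catalysed acetylation of the secondary alcohol proceeds with retention because the C–O bond is not broken.

Step 10
Reactants: 13 (5S)-5-(hydroxymethyl)dihydrofuran-2(3H)-one
Product: 14 (2S)-5-oxotetrahydrofuran-2-carbaldehyde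
Conditions: Dess–Martin periodinane, CH2Cl2, 0 °C → rt; used crude
Reagents that add atoms: none
Why: Dess–Martin oxidation of the primary alcohol under near-neutral conditions gives the α-oxy aldehyde without epimerisation.

Step 11
Reactants: 14 (2S)-5-oxotetrahydrofuran-2-carbaldehyde
Product: 15 (5S)-5-(2-methylprop-1-en-1-yl)dihydrofuran-2(3H)-one
Conditions: i-PrPPh3I, n-BuLi, THF, 0 °C; then 14, −78 °C → rt
Reagents that add atoms: isopropyltriphenylphosphonium iodide, CC(C)[P+](c1ccccc1)(c1ccccc1)c1ccccc1.[I-]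
Why: Wittig olefination with the non-stabilised isopropylidene ylide at −78 °C is selective for the aldehyde over the lactone carbonyl; the S centre (C14 of the target) comes unchanged from the chiral pool.

Step 12
Reactants: 15 (5S)-5-(2-methylprop-1-en-1-yl)dihydrofuran-2(3H)-one
Product: 16 (3Z,5S)-3-(hydroxymethylidene)-5-(2-methylprop-1-en-1-yl)dihydrofuran-2(3H)-one
Conditions: HCO2Et, NaH, EtOH (cat.), Et2O, 0 °C → rt; cold 1 M HCl work-up
Reagents that add atoms: ethyl formate, CCOC=O
Why: Crossed Claisen condensation (α-formylation) of the lactone is driven by formation of the stabilised sodium enolate of the product; the γ-stereocentre is not acidic and the product is the hydrogen-bonded Z enol.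

Step 13
Reactants: 16 (3Z,5S)-3-(hydroxymethylidene)-5-(2-methylprop-1-en-1-yl)dihydrofuran-2(3H)-one
Product: 17 (Z)-[(5S)-5-(2-methylprop-1-en-1-yl)-2-oxodihydrofuran-3(2H)-ylidene]methyl trifluoromethanesulfonate
Conditions: Tf2O, Et3N, LiOTf, CH2Cl2, −78 °C
Reagents that add atoms: trifluoromethanesulfonic anhydride, O=S(=O)(OS(=O)(=O)C(F)(F)F)C(F)(F)F
Why: Chelation-controlled O-triflation: lithium holds the enolate oxygen and the lactone carbonyl oxygen on the same side, so the triflate ends up cis to the C=O (Z).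

Step 14
Reactants: 12 (1R,3E,7E)-4,8-dimethyl-1-(5-oxo-2,5-dihydrofuran-3-yl)deca-3,7,9-trien-1-yl acetate; 17 (Z)-[(5S)-5-(2-methylprop-1-en-1-yl)-2-oxodihydrofuran-3(2H)-ylidene]methyl trifluoromethanesulfonate
Product: 19 (1R,3E,7E,11Z)-4,8-dimethyl-11-[(5S)-5-(2-methylprop-1-en-1-yl)-2-oxodihydrofuran-3(2H)-ylidene]-1-(5-oxo-2,5-dihydrofuran-3-yl)undeca-3,7-dien-1-yl acetate (target), via alkylborane 18 (not isolated)
Conditions: 9-BBN (1.2 equiv), THF, 0 °C → rt; then aq. K3PO4, 17, Pd(dppf)Cl2·CH2Cl2 (8 mol%), AsPh3, DMF, rt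
Reagents that add atoms: none
Why: Anti-Markovnikov hydroboration of the terminal vinyl group by 9-BBN (far faster than trisubstituted alkenes or unsaturated lactones) is followed by B-alkyl Suzuki–Miyaura coupling, which retains the enol triflate geometry and so delivers the Z-alkylidene lactone.

**Compound list**

1 | geraniol, (2E)-3,7-dimethylocta-2,6-dien-1-ol | OC/C=C(\C)CCC=C(C)C | starting material
2 | methyl (2E)-3,7-dimethylocta-2,6-dien-1-yl carbonate | COC(=O)OC/C=C(\C)CCC=C(C)C | intermediate
3 | methyl (2E,6E)-8-hydroxy-3,7-dimethylocta-2,6-dien-1-yl carbonate | COC(=O)OC/C=C(\C)CC/C=C(\C)CO | intermediate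
4 | methyl (2E,6E)-3,7-dimethyl-8-oxoocta-2,6-dien-1-yl carbonate | COC(=O)OC/C=C(\C)CC/C=C(\C)C=O | intermediate
5 | methyl (2E,6E)-3,7-dimethylnona-2,6,8-trien-1-yl carbonate | COC(=O)OC/C=C(\C)CC/C=C(\C)C=C | intermediate
6 | 2,2-dimethyl-1,3-dioxan-5-one | CC1(C)OCC(=O)CO1 | starting material
7 | [(2,2-dimethyl-4H-1,3-dioxin-5-yl)oxy](trimethyl)silane | CC1(C)OCC(O[Si](C)(C)C)=CO1 | intermediate
8 | (4R)-4-[(2E,6E)-3,7-dimethylnona-2,6,8-trien-1-yl]-2,2-dimethyl-1,3-dioxan-5-one | CC1(C)OCC(=O)[C@@H](C/C=C(\C)CC/C=C(\C)C=C)O1 | intermediate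
9 | ethyl (2E)-2-[(4R)-4-[(2E,6E)-3,7-dimethylnona-2,6,8-trien-1-yl]-2,2-dimethyl-1,3-dioxan-5-ylidene]acetate | CCOC(=O)/C=C1\COC(C)(C)O[C@@H]1C/C=C(\C)CC/C=C(\C)C=C | intermediate
10 | ethyl (2E,4R,6E,10E)-4-hydroxy-3-(hydroxymethyl)-7,11-dimethyltrideca-2,6,10,12-tetraenoate | CCOC(=O)/C=C(\CO)[C@H](O)C/C=C(\C)CC/C=C(\C)C=C | intermediate
11 | 4-[(1R,3E,7E)-1-hydroxy-4,8-dimethyldeca-3,7,9-trien-1-yl]furan-2(5H)-one | O[C@H](C/C=C(\C)CC/C=C(\C)C=C)C1=CC(=O)OC1 | intermediate
12 | (1R,3E,7E)-4,8-dimethyl-1-(5-oxo-2,5-dihydrofuran-3-yl)deca-3,7,9-trien-1-yl acetate | CC(=O)O[C@H](C/C=C(\C)CC/C=C(\C)C=C)C1=CC(=O)OC1 | intermediate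
13 | (5S)-5-(hydroxymethyl)dihydrofuran-2(3H)-one | OC[C@@H]1CCC(=O)O1 | starting material
14 | (2S)-5-oxotetrahydrofuran-2-carbaldehyde | O=C[C@@H]1CCC(=O)O1 | intermediate
15 | (5S)-5-(2-methylprop-1-en-1-yl)dihydrofuran-2(3H)-one | CC(C)=C[C@@H]1CCC(=O)O1 | intermediate
16 | (3Z,5S)-3-(hydroxymethylidene)-5-(2-methylprop-1-en-1-yl)dihydrofuran-2(3H)-one | O/C=C1/C[C@@H](C=C(C)C)OC1=O | intermediate
17 | (Z)-[(5S)-5-(2-methylprop-1-en-1-yl)-2-oxodihydrofuran-3(2H)-ylidene]methyl trifluoromethanesulfonate | O=S(=O)(O/C=C1/C[C@@H](C=C(C)C)OC1=O)C(F)(F)F | intermediate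
18 | (1R,3E,7E)-10-(9-borabicyclo[3.3.1]nonan-9-yl)-4,8-dimethyl-1-(5-oxo-2,5-dihydrofuran-3-yl)deca-3,7-dien-1-yl acetate | CC(=O)O[C@H](C/C=C(\C)CC/C=C(\C)CCB1C2CCCC1CCC2)C1=CC(=O)OC1 | intermediate
19 | (1R,3E,7E,11Z)-4,8-dimethyl-11-[(5S)-5-(2-methylprop-1-en-1-yl)-2-oxodihydrofuran-3(2H)-ylidene]-1-(5-oxo-2,5-dihydrofuran-3-yl)undeca-3,7-dien-1-yl acetate (CNP0310925.2) | CC(=O)O[C@H](C/C=C(\C)CC/C=C(\C)CC/C=C1/C[C@@H](C=C(C)C)OC1=O)C1=CC(=O)OC1 | target

**Totals and risk**

Total steps: 14. Longest linear sequence: 9 steps (1, 2, 3, 4, 6, 7, 8, 9, 14).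

Steps most likely to fail:

Step 6 (the proposed new allylation). Likely failure modes are attack at the tertiary allyl terminus, base-induced elimination of the π-allyl to a tetraene, or low enantioselectivity. The fallback is the known Enders hydrazone alkylation; it sets out from 5 and 6 and comes back at 8. The carbonate of 5 is removed with K2CO3 in MeOH to give (2E,6E)-3,7-dimethylnona-2,6,8-trien-1-ol F1, which PBr3 in Et2O at −10 °C converts to (2E,6E)-1-bromo-3,7-dimethylnona-2,6,8-triene F2. Ketone 6 is condensed with (R)-1-amino-2-(methoxymethyl)pyrrolidine (RAMP) to give (2R)-N-(2,2-dimethyl-1,3-dioxan-5-ylidene)-2-(methoxymethyl)pyrrolidin-1-amine F3. Deprotonation with t-BuLi (THF, −78 °C) and alkylation with F2 at −100 °C gives (2R)-N-[(4R,5Z)-4-[(2E,6E)-3,7-dimethylnona-2,6,8-trien-1-yl]-2,2-dimethyl-1,3-dioxan-5-ylidene]-2-(methoxymethyl)pyrrolidin-1-amine F4. RAMP should give 4R, the mirror image of the 4S outcome I recall for SAMP with this ketone. Two-phase cleavage with saturated aqueous oxalic acid and Et2O returns 8 with the acetonide intact.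

Step 7 (Wittig geometry on the 4-substituted dioxanone). The wrong alkene isomer would lactonise through the secondary hydroxyl in step 8 and give the isomeric butenolide. The fallback sets out from 8 and comes back at 11. The acetonide of 8 is hydrolysed (AcOH–H2O 4:1, 40 °C) to (3R,5E,9E)-1,3-dihydroxy-6,10-dimethyldodeca-5,9,11-trien-2-one F8. (Triphenylphosphoranylidene)ketene (Ph3P=C=C=O, 1.0 equiv, THF, 50 °C) adds to the less hindered primary hydroxyl, and the resulting phosphorane ester closes onto the ketone by intramolecular Wittig reaction. Once the primary hydroxyl has reacted, only the 4-substituted butenolide 11 can form; this is the classical construction of cardenolide butenolides from α-hydroxy ketones.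

Step 14 (fragment union). Risks are hydrolysis or isomerisation of the enol triflate in aqueous base and interference from the allylic acetate under zerovalent palladium. The fallback sets out from 12 (with 17) and comes back at 19. Hydroboration of 12 with 9-BBN as before, but with oxidative work-up (NaBO3·4H2O, THF–H2O), gives (1R,3E,7E)-10-hydroxy-4,8-dimethyl-1-(5-oxo-2,5-dihydrofuran-3-yl)deca-3,7-dien-1-yl acetate F5. I2, PPh3 and imidazole convert it to (1R,3E,7E)-10-iodo-4,8-dimethyl-1-(5-oxo-2,5-dihydrofuran-3-yl)deca-3,7-dien-1-yl acetate F6. Zinc dust and LiCl in THF give (1R,3E,7E)-10-(iodozincio)-4,8-dimethyl-1-(5-oxo-2,5-dihydrofuran-3-yl)deca-3,7-dien-1-yl acetate F7. This is coupled with 17 under base-free Negishi conditions (Pd(PPh3)4, THF, rt), again with retention at the enol triflate, to give 19.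

Further compounds
F1 | step 6 | (2E,6E)-3,7-dimethylnona-2,6,8-trien-1-ol | OC/C=C(\C)CC/C=C(\C)C=C
F2 | step 6 | (2E,6E)-1-bromo-3,7-dimethylnona-2,6,8-triene | BrC/C=C(\C)CC/C=C(\C)C=C
F3 | step 6 | (2R)-N-(2,2-dimethyl-1,3-dioxan-5-ylidene)-2-(methoxymethyl)pyrrolidin-1-amine | COC[C@H]1CCCN1N=C1COC(C)(C)OC1
F4 | step 6 | (2R)-N-[(4R,5Z)-4-[(2E,6E)-3,7-dimethylnona-2,6,8-trien-1-yl]-2,2-dimethyl-1,3-dioxan-5-ylidene]-2-(methoxymethyl)pyrrolidin-1-amine | COC[C@H]1CCCN1/N=C1/COC(C)(C)O[C@@H]1C/C=C(\C)CC/C=C(\C)C=C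
F8 | step 7 | (3R,5E,9E)-1,3-dihydroxy-6,10-dimethyldodeca-5,9,11-trien-2-one | OCC(=O)[C@H](O)C/C=C(\C)CC/C=C(\C)C=C
F5 | step 14 | (1R,3E,7E)-10-hydroxy-4,8-dimethyl-1-(5-oxo-2,5-dihydrofuran-3-yl)deca-3,7-dien-1-yl acetate | CC(=O)O[C@H](C/C=C(\C)CC/C=C(\C)CCO)C1=CC(=O)OC1
F6 | step 14 | (1R,3E,7E)-10-iodo-4,8-dimethyl-1-(5-oxo-2,5-dihydrofuran-3-yl)deca-3,7-dien-1-yl acetate | CC(=O)O[C@H](C/C=C(\C)CC/C=C(\C)CCI)C1=CC(=O)OC1
F7 | step 14 | (1R,3E,7E)-10-(iodozincio)-4,8-dimethyl-1-(5-oxo-2,5-dihydrofuran-3-yl)deca-3,7-dien-1-yl acetate | CC(=O)O[C@H](C/C=C(\C)CC/C=C(\C)CC[Zn]I)C1=CC(=O)OC1
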